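The data are simulated with made-up constants; the scatter is artificial.

Each starting material that becomes target spends one partner, and the side step spends none. So the fall of [partner], counted on its own charge, stays within what I call the toll, the charge of starting material over the charge of partner.

the same everywhere: starting material 0.20 M

| flask | partner | remark | time |
|---|---|---|---|
| maple | 1.4 M | run made earlier |  |
| alder | 2.2 M | run made earlier |  |
| flask | 1.00 M |  | 25 min |

| run | time / min | target / % | starting material / % |
|---|---|---|---|
| maple | 1.50 | 3.8 | 94.9 |
| maple | 2.50 | 20.2 | 73.4 |
| maple | 4.00 | 56.2 | 16.9 |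
| maple | 6.00 | 50.8 | 2.7 |
| maple | 10.0 | 29.8 | 0 |
| maple | 15.0 | 15.9 | 0 |
| maple | 25.0 | 9.2 | 0 |
| alder | 1.50 | 22.2 | 74.5 |
| alder | 2.50 | 67.9 | 12.4 |
| alder | 4.00 | 61.3 | 0.6 |
| alder | 6.00 | 47.1 | 0.6 |
| alder | 10.0 | 28.4 | 0 |
| alder | 15.0 | 17.0 | 0 |
| alder | 25.0 | 8.9 | 0 |

(scatter of a reading: 0.5 percentage points)

- the best time, 25 min at the latest, for target
- the amount of target, in percent of the starting material charged, at that time
- the first time at which target reaches 32 %, in the same percent, in min

My bench rule is that partner, charged in excess over the starting material (the limiting reagent), stays nearly constant, so the time scale of a run goes as one over [partner]. The runs support this: maple at 4.00 min holds 16.9 % of starting material and alder at 2.50 min holds 12.4 %. Those times stand in the ratio 1.60, and the partners in the ratio 1.57.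

The border is the toll. It is 14.3 % in maple, 9.09 % in alder and 20.0 % in this flask, which is larger than in either run. So I correct the rule, taking the mean partner as its charge less half the toll:

stretch of the maple clock = 1.44

best time ≈ 5.78 min, from maple's highest reading

32 % reached between 3.61 min and 5.78 min

The highest reading is 67.9 % in alder and 56.2 % in maple, lower with less partner, so I expect the peak in this flask below 56.2 %.

The forecast says 6.5 min, 46.5 % and 4.6 min, adding “so it hurts more at low partner”.

The flask gives 6.46 min, 45.1 % and 4.60 min: the crossing lies inside my bracket, and the best time stands 0.680 min later than mine.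

    starting material + partner + target → 2 target (k = 0.140 M⁻² s⁻¹)
    starting material + partner → target (k = 5.30 × 10⁻⁵ M⁻¹ s⁻¹)
    target ⇌ isomer of the product (K = 1.30, k = 0.00120 s⁻¹)
    target → over-reaction product (k = 0.00150 s⁻¹)
    starting material + target → side product (k = 0.0210 M⁻¹ s⁻¹)

At 4.53 min the flask makes target 2.72 times as fast as it uses it up, each step taken net. At 25.0 min that ratio is 0.442, and the flask holds 8.85 % of target. Each side product counts as two, one of them starting material that spent no partner, so with 27.9 % of side product in the flask the toll leaves 82.8 % of partner, and the flask holds 82.8 %. With 0.12 M of starting material the same reckoning gives 89.7 %, and that neighbour flask holds 89.7 %.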